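**Plan** (lignan locants: C7 carbinol carbon, C8 the ring carbon bearing it, C9 the neighbouring OCH2; C7', C8', C9' the matching atoms on the benzyl side)
- Retrosynthesis first removes the two phenol benzyl ethers and the two hydrogens at C8 and C8', leading back to a 3,4-disubstituted 2,5-dihydrofuran with a C8=C8' double bond.
- That double bond is cut and SO2 is placed between C8 and C8'. The two carbons flanking sulfur in 1,4-oxathiane 4,4-dioxide become C8 and C8', and its ring oxygen with the two adjacent CH2 groups maps onto O, C9 and C9' of the oxolane, so loss of SO2 contracts the six-membered sulfone to the five-membered ether.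
- The arms are cut at C7–C8 (acylation of the α-sulfonyl carbanion by a vanillate ester) and at C7'–C8' (benzylation of the other α-carbanion by a vanillyl bromide).
- Forward order: benzylation, acylation, ketone reduction, silylation, ring contraction (the only ring-forming event; the sulfone ring is bought), desilylation, hydrogenation, debenzylation.
- Stereochemistry: C7 comes from catalyst-controlled asymmetric transfer hydrogenation of the aryl ketone; C8 and C8' are set together by one syn addition of H2 directed by the C7 hydroxyl.

Key step: step 6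

Remark: the carbinol centre C7 is labelled R while C8 carries sulfur or is an alkene carbon and S once C8 is a saturated CH; this is a change of priority only, the spatial arrangement set in step 4 is never altered.

**Step 1**
Reactants: 1 4-(benzyloxy)-3-methoxybenzyl alcohol
Product: 2 4-(benzyloxy)-3-methoxybenzyl bromide
Conditions: PBr3 (0.4 equiv), Et2O, 0 °C; used crude
Reagents that add atoms: phosphorus tribromide, BrP(Br)Br
Why: Alcohol-to-bromide substitution with PBr3, in which the primary benzylic hydroxyl is activated as a phosphite ester and displaced by bromide in an SN2 step, should proceed cleanly at 0 °C without touching the aryl benzyl ether, and the labile electron-rich bromide is used at once.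

**Step 2**
Reactants: 3 1,4-oxathiane 4,4-dioxide; 2 4-(benzyloxy)-3-methoxybenzyl bromide
Product: 5 3-[4-(benzyloxy)-3-methoxybenzyl]-1,4-oxathiane 4,4-dioxide (racemic), via 3-lithio-1,4-oxathiane 4,4-dioxide 4 (not isolated)
Conditions: 3 (1.5 equiv), n-BuLi (1.4 equiv), THF, −78 °C; then 2 (1.0 equiv), −78 → −40 °C
Reagents that add atoms: none
Why: α-Sulfonyl carbanion alkylation, in which n-BuLi removes one of the four equivalent α-protons at −78 °C and the carbanion is benzylated in an SN2 step by the very reactive bromide before ring opening by β-elimination of the ring oxygen can intervene, should give the mono-benzyl sulfone because the excess of sulfone holds back double alkylation, and the new centre (future C8') may be racemic since it becomes sp2 in step 6.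

**Step 3**
Reactants: 5 3-[4-(benzyloxy)-3-methoxybenzyl]-1,4-oxathiane 4,4-dioxide; 6 methyl 4-(benzyloxy)-3-methoxybenzoate
Product: 8 [4-(benzyloxy)-3-methoxyphenyl]{5-[4-(benzyloxy)-3-methoxybenzyl]-4,4-dioxido-1,4-oxathian-3-yl}methanone (keto sulfone as a mixture of stereoisomers), via 5-lithio-3-[4-(benzyloxy)-3-methoxybenzyl]-1,4-oxathiane 4,4-dioxide 7 (not isolated)
Conditions: LiN(i-Pr)2 (2.2 equiv), THF, −78 °C; then 6 (1.2 equiv), −78 → −30 °C; aq NH4Cl
Reagents that add atoms: none
Why: Claisen-type acylation of an α-sulfonyl carbanion, in which the amide base deprotonates the unsubstituted α-CH2 (future C8) in preference to the hindered tertiary C8'–H, the carbanion adds to the ester with loss of methoxide, and the second equivalent of base stores the acidic β-keto sulfone as its enolate so that it neither quenches unreacted carbanion nor is attacked again, should give the keto sulfone with both ring centres deliberately left unresolved.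

**Step 4**
Reactants: 8 keto sulfone
Product: 9 (R)-[4-(benzyloxy)-3-methoxyphenyl]{5-[4-(benzyloxy)-3-methoxybenzyl]-4,4-dioxido-1,4-oxathian-3-yl}methanol (ring centres mixed)
Conditions: RuCl(p-cymene)[(S,S)-TsDPEN] (2 mol %), HCO2H–Et3N (5:2), DMF, 40 °C
Reagents that add atoms: none
Why: Noyori-type asymmetric transfer hydrogenation, in which the ruthenium hydride and the ligand N–H deliver hydride and proton to the aryl ketone through the outer-sphere six-membered transition state with the aryl ring held under the cymene ligand, should give with the (S,S) catalyst the carbinol of the same spatial sense as an (S)-1-arylethanol (labelled R here because the sulfonyl-bearing C8 outranks the aryl group), while the acidic C8–H between carbonyl and sulfonyl equilibrates under Et3N so that both C8 epimers drain through the faster-reducing one (dynamic kinetic resolution) and C7 is set by the catalyst alone.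

**Step 5**
Reactants: 9 (R)-hydroxy sulfone
Product: 10 3-[4-(benzyloxy)-3-methoxybenzyl]-5-{(R)-[4-(benzyloxy)-3-methoxyphenyl][(tert-butyldimethylsilyl)oxy]methyl}-1,4-oxathiane 4,4-dioxide (ring centres mixed)
Conditions: TBSOTf, 2,6-lutidine, CH2Cl2, 0 °C
Reagents that add atoms: tert-butyldimethylsilyl trifluoromethanesulfonate, CC(C)(C)[Si](C)(C)OS(=O)(=O)C(F)(F)F
Why: O-Silylation with a silyl triflate and a hindered pyridine base should cap the hindered secondary carbinol without ever forming its alkoxide, so retro-aldol cleavage of the β-hydroxy sulfone is avoided and C7 is untouched, and the TBS ether is chosen because it should survive KOH on alumina yet leave with fluoride under non-acidic conditions.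

**Step 6**
Reactants: 10 silylated 3,5-disubstituted 1,4-oxathiane 4,4-dioxide
Product: 13 tert-butyl{(R)-[4-(benzyloxy)-3-methoxyphenyl]{4-[4-(benzyloxy)-3-methoxybenzyl]-2,5-dihydrofuran-3-yl}methoxy}dimethylsilane, via C8'-bromo sulfone 11 (not isolated), via bicyclic episulfone 12 (not isolated)
Conditions: CBr2F2 (excess), KOH/Al2O3, t-BuOH–CH2Cl2, 0 °C → rt
Reagents that add atoms: none
Why: KOH on alumina should first remove the less hindered C8'–H and the carbanion takes bromine from CBr2F2 to give 11; deprotonation at C8 is then followed by intramolecular displacement of bromide, which forms the C8–C8' bond and closes the three-membered episulfone ring of 12 in a 3-exo-tet mode (the same bond completes the oxolane ring, 5-exo-tet), and cheletropic loss of SO2 leaves the ring alkene of 13. The closest known reaction type is the in-situ halogenative Ramberg–Bäcklund contraction of α,α'-disubstituted six-membered cyclic sulfones (thianes to cyclopentenes, thiomorpholine S,S-dioxides to 3-pyrrolines), which also delivers tetrasubstituted alkenes. No stereocentre is created: C8 and C8' both become sp2, so the mixed ring configuration of 10 converges, the alkene can only be cis inside the five-membered ring, and C7 is untouched because its hydrogen is not acidic. The selectivity needed is 1,3-elimination ahead of β-elimination of the silyloxy group from the C8 carbanion, and it should be secured because the bulky CH(OTBS)Ar arm steers the first deprotonation and bromination to C8', so that the C8 carbanion only arises when a bromide, a far better leaving group than a silanolate, is already placed for ring closure. β-Elimination of the ring oxygen, open to either carbanion, is reversible since the alkoxide stays tethered to the vinyl sulfone and can re-add in an oxa-Michael sense, and CBr2F2 is used because the difluorocarbene it releases should not add to the electron-rich alkene.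

**Step 7**
Reactants: 13 dihydrofuran silyl ether
Product: 14 (R)-[4-(benzyloxy)-3-methoxyphenyl]{4-[4-(benzyloxy)-3-methoxybenzyl]-2,5-dihydrofuran-3-yl}methanol
Conditions: n-Bu4NF, THF, 0 °C → rt; aq NH4Cl
Reagents that add atoms: none
Why: Fluoride-induced desilylation, driven by the strength of the Si–F bond, should cleave the secondary silyl ether under non-acidic conditions that leave the ionisable allylic and benzylic carbinol, the ring alkene and the benzyl ethers unchanged and C7 with its configuration.

**Step 8**
Reactants: 14 allylic alcohol
Product: 15 (S)-[4-(benzyloxy)-3-methoxyphenyl]{(3R,4S)-4-[4-(benzyloxy)-3-methoxybenzyl]oxolan-3-yl}methanol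
Conditions: [Ir(cod)(PCy3)(py)]PF6 (10 mol %, two portions), H2 (1 atm), CH2Cl2, rt
Reagents that add atoms: none
Why: Hydroxyl-directed homogeneous hydrogenation, in which the cationic iridium centre binds the C7 hydroxyl and the tetrasubstituted ring alkene at once while allylic 1,3-strain with the cis C7' methylene holds the C7–H bond in the alkene plane and so places the hydroxyl over one face only, should deliver both hydrogens to that face in one syn addition and thereby set C8 (R) and C8' (S) together, cis to each other and in the relation to C7 that the target requires.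

**Step 9**
Reactants: 15 di-O-benzyl oxolane
Product: 16 4-[(S)-hydroxy{(3R,4S)-4-[(4-hydroxy-3-methoxyphenyl)methyl]oxolan-3-yl}methyl]-2-methoxyphenol (CNP0234428.2)
Conditions: H2 (1 atm), 10% Pd/C, EtOAc–EtOH, rt; stopped after two equivalents of H2
Reagents that add atoms: none
Why: Catalytic hydrogenolysis of aryl benzyl ethers on the palladium surface under neutral conditions should cleave the two O–CH2Ph bonds faster than the secondary benzylic C7–OH bond, so that stopping at two equivalents of H2 releases both phenols and gives the target with its three stereocentres unchanged.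

**Compound list**
1 | 4-(benzyloxy)-3-methoxybenzyl alcohol | COc1cc(CO)ccc1OCc1ccccc1 | starting material
2 | 4-(benzyloxy)-3-methoxybenzyl bromide | COc1cc(CBr)ccc1OCc1ccccc1 | intermediate
3 | 1,4-oxathiane 4,4-dioxide | O=S1(=O)CCOCC1 | starting material
4 | 3-lithio-1,4-oxathiane 4,4-dioxide (formed in the flask in step 2) | [Li]C1COCCS1(=O)=O | intermediate
5 | 3-[4-(benzyloxy)-3-methoxybenzyl]-1,4-oxathiane 4,4-dioxide (racemic) | COc1cc(CC2COCCS2(=O)=O)ccc1OCc1ccccc1 | intermediate
6 | methyl 4-(benzyloxy)-3-methoxybenzoate | COC(=O)c1ccc(OCc2ccccc2)c(OC)c1 | starting material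
7 | 5-lithio-3-[4-(benzyloxy)-3-methoxybenzyl]-1,4-oxathiane 4,4-dioxide (formed in the flask in step 3) | [Li]C1COCC(Cc2ccc(OCc3ccccc3)c(OC)c2)S1(=O)=O | intermediate
8 | [4-(benzyloxy)-3-methoxyphenyl]{5-[4-(benzyloxy)-3-methoxybenzyl]-4,4-dioxido-1,4-oxathian-3-yl}methanone (stereoisomer mixture) | COc1cc(CC2COCC(C(=O)c3ccc(OCc4ccccc4)c(OC)c3)S2(=O)=O)ccc1OCc1ccccc1 | intermediate
9 | (R)-[4-(benzyloxy)-3-methoxyphenyl]{5-[4-(benzyloxy)-3-methoxybenzyl]-4,4-dioxido-1,4-oxathian-3-yl}methanol (ring centres mixed) | COc1cc(CC2COCC([C@H](O)c3ccc(OCc4ccccc4)c(OC)c3)S2(=O)=O)ccc1OCc1ccccc1 | intermediate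
10 | 3-[4-(benzyloxy)-3-methoxybenzyl]-5-{(R)-[4-(benzyloxy)-3-methoxyphenyl][(tert-butyldimethylsilyl)oxy]methyl}-1,4-oxathiane 4,4-dioxide (ring centres mixed; key-step precursor) | COc1cc(CC2COCC([C@H](O[Si](C)(C)C(C)(C)C)c3ccc(OCc4ccccc4)c(OC)c3)S2(=O)=O)ccc1OCc1ccccc1 | intermediate
11 | C8'-bromo sulfone: 3-[4-(benzyloxy)-3-methoxybenzyl]-3-bromo-5-{(R)-[4-(benzyloxy)-3-methoxyphenyl][(tert-butyldimethylsilyl)oxy]methyl}-1,4-oxathiane 4,4-dioxide (formed in the flask in step 6) | COc1cc(CC2(Br)COCC([C@H](O[Si](C)(C)C(C)(C)C)c3ccc(OCc4ccccc4)c(OC)c3)S2(=O)=O)ccc1OCc1ccccc1 | intermediate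
12 | bicyclic episulfone: 1-[4-(benzyloxy)-3-methoxybenzyl]-5-{(R)-[4-(benzyloxy)-3-methoxyphenyl][(tert-butyldimethylsilyl)oxy]methyl}-3-oxa-6-thiabicyclo[3.1.0]hexane 6,6-dioxide (cis-fused; formed in the flask in step 6) | COc1cc(CC23COCC2([C@H](O[Si](C)(C)C(C)(C)C)c5ccc(OCc6ccccc6)c(OC)c5)S3(=O)=O)ccc1OCc1ccccc1 | intermediate
13 | tert-butyl{(R)-[4-(benzyloxy)-3-methoxyphenyl]{4-[4-(benzyloxy)-3-methoxybenzyl]-2,5-dihydrofuran-3-yl}methoxy}dimethylsilane (key-step product) | COc1cc(CC2=C(COC2)[C@H](O[Si](C)(C)C(C)(C)C)c2ccc(OCc3ccccc3)c(OC)c2)ccc1OCc1ccccc1 | intermediate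
14 | (R)-[4-(benzyloxy)-3-methoxyphenyl]{4-[4-(benzyloxy)-3-methoxybenzyl]-2,5-dihydrofuran-3-yl}methanol | COc1cc(CC2=C(COC2)[C@H](O)c2ccc(OCc3ccccc3)c(OC)c2)ccc1OCc1ccccc1 | intermediate
15 | (S)-[4-(benzyloxy)-3-methoxyphenyl]{(3R,4S)-4-[4-(benzyloxy)-3-methoxybenzyl]oxolan-3-yl}methanol | COc1cc(C[C@@H]2COC[C@@H]2[C@H](O)c2ccc(OCc3ccccc3)c(OC)c2)ccc1OCc1ccccc1 | intermediate
16 | 4-[(S)-hydroxy{(3R,4S)-4-[(4-hydroxy-3-methoxyphenyl)methyl]oxolan-3-yl}methyl]-2-methoxyphenol (7S,8R,8'S; ring substituents cis) | COc1cc(C[C@@H]2COC[C@@H]2[C@H](O)c2ccc(O)c(OC)c2)ccc1O | target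

**Step count**
Total steps: 9. Longest linear sequence: 9 steps (1 → 2 → 5 → 8 → 9 → 10 → 13 → 14 → 15 → 16).

**Steps most likely to fail**

Step 6 (ring contraction). The C8 carbanion may lose the C7 silyloxy group by β-elimination faster than it closes the episulfone. Bromination may also start at C8 or occur twice, and either course would divert material from the 1,3-elimination. The fallback leaves the sulfone and builds the same ring alkene by cross-coupling; it sets out from bromide 2 and comes back to the route at allylic alcohol 14.
- Purchased methyl 4-oxotetrahydrofuran-3-carboxylate is converted with Tf2O and i-Pr2NEt (CH2Cl2, −78 °C) into the enol triflate methyl 4-{[(trifluoromethyl)sulfonyl]oxy}-2,5-dihydrofuran-3-carboxylate F1.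
- Zinc dust in THF containing LiCl inserts into bromide 2 to give [4-(benzyloxy)-3-methoxybenzyl]zinc bromide F2.
- Negishi coupling of F2 with F1 under Pd(PPh3)4 should give methyl 4-[4-(benzyloxy)-3-methoxybenzyl]-2,5-dihydrofuran-3-carboxylate F3, in which the C8=C8' bond and both ring CH2–O groups are in place.
- Reduction with i-Bu2AlH (CH2Cl2, −78 °C) should give {4-[4-(benzyloxy)-3-methoxybenzyl]-2,5-dihydrofuran-3-yl}methanol F4, and MnO2 then the aldehyde 4-[4-(benzyloxy)-3-methoxybenzyl]-2,5-dihydrofuran-3-carbaldehyde F5.
- The aryl group and C7 are introduced together by catalytic asymmetric aryl transfer. Purchased [4-(benzyloxy)-3-methoxyphenyl]boronic acid and Et2Zn give [4-(benzyloxy)-3-methoxyphenyl](ethyl)zinc F6, which adds to F5 under a chiral β-amino alcohol ligand such as 3-exo-morpholinoisoborneol. The ligand enantiomer is chosen to deliver the R carbinol, giving 14.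

Step 8 (directed hydrogenation). The iridium catalyst may deactivate before the hindered tetrasubstituted alkene is consumed. The acidic metal hydride may ionise the allylic, alkoxybenzylic carbinol or isomerise it to the saturated ketone. Facial selectivity would erode if the hydroxyl does not stay bound. The fallback sets out from 14 and comes back at 15 without passing through any new compound (F0).
- 14 is hydrogenated over the heterogeneous catalyst 5% Rh/Al2O3 under H2 in EtOAc at room temperature; rhodium is chosen because it saturates alkenes with little hydrogenolysis of allylic or benzylic C–O bonds.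
- Face selection then rests on adsorption rather than on coordination to a soluble cationic metal. In the conformer fixed by allylic strain, the aryl group covers one face of the ring alkene, while the small hydroxyl, which also anchors to the metal surface, lies on the other.
- Syn addition from the hydroxyl face should give the same cis isomer 15.

Step 3 (acylation). Addition of the hindered secondary carbanion to the electron-rich ester may be slow, so that on warming ring opening by β-elimination of the ring oxygen and proton transfer from the product compete. The fallback replaces acylation by addition to an aldehyde followed by oxidation; it sets out from 5 and comes back at 8.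
- 5 is lithiated with n-BuLi at −78 °C to carbanion 7.
- Purchased 4-(benzyloxy)-3-methoxybenzaldehyde is added at −78 °C, where addition to an aldehyde is fast, to give [4-(benzyloxy)-3-methoxyphenyl]{5-[4-(benzyloxy)-3-methoxybenzyl]-4,4-dioxido-1,4-oxathian-3-yl}methanol as a mixture of all stereoisomers F7.
- Oxidation with Dess–Martin periodinane (CH2Cl2, NaHCO3) should give keto sulfone 8.

**Further compounds**
F1 | step 6 | methyl 4-{[(trifluoromethyl)sulfonyl]oxy}-2,5-dihydrofuran-3-carboxylate | COC(=O)C1=C(OS(=O)(=O)C(F)(F)F)COC1
F2 | step 6 | [4-(benzyloxy)-3-methoxybenzyl]zinc bromide | COc1cc(C[Zn]Br)ccc1OCc1ccccc1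
F3 | step 6 | methyl 4-[4-(benzyloxy)-3-methoxybenzyl]-2,5-dihydrofuran-3-carboxylate | COC(=O)C1=C(Cc2ccc(OCc3ccccc3)c(OC)c2)COC1
F4 | step 6 | {4-[4-(benzyloxy)-3-methoxybenzyl]-2,5-dihydrofuran-3-yl}methanol | OCC1=C(Cc2ccc(OCc3ccccc3)c(OC)c2)COC1
F5 | step 6 | 4-[4-(benzyloxy)-3-methoxybenzyl]-2,5-dihydrofuran-3-carbaldehyde | O=CC1=C(Cc2ccc(OCc3ccccc3)c(OC)c2)COC1
F6 | step 6 | [4-(benzyloxy)-3-methoxyphenyl](ethyl)zinc | CC[Zn]c1ccc(OCc2ccccc2)c(OC)c1
F0 | step 8 | none | none
F7 | step 3 | [4-(benzyloxy)-3-methoxyphenyl]{5-[4-(benzyloxy)-3-methoxybenzyl]-4,4-dioxido-1,4-oxathian-3-yl}methanol (all stereoisomers) | COc1cc(CC2COCC(C(O)c3ccc(OCc4ccccc4)c(OC)c3)S2(=O)=O)ccc1OCc1ccccc1
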